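The earlier runs and the new flask stem from a simulated flask with constants of no real substance, and the scatter is random.

Slowness is what these flasks show first: target comes over tens of hours. We read it as a concentration rather than in percent, for percent is reckoned on substrate charges that differ between the flasks. Free catalyst takes up partner, then substrate, and releases target, while capture agent can trap an intermediate on the way.

| flask | substrate | partner | capture agent | free catalyst | temperature | remark | time |
|---|---|---|---|---|---|---|---|
| north-west | 0.057 M | 0.0475 M | 5 mM | 0.10 mM | 55 °C | run made earlier |  |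
| north-east | 0.10 M | 0.0475 M | 5 mM | 0.10 mM | 66 °C | run made earlier |  |
| west | 0.19 M | 0.0475 M | 5 mM | 0.10 mM | 55 °C | run made earlier |  |
| alpha | 0.20 M | 0.0475 M | 5.00 mM | 0.10 mM | 60 °C |  | 30 h |
| eta | 0.050 M | 0.0475 M | 5.00 mM | 0.10 mM | 60 °C |  | 30 h |

- north-west (time / h: target / %, substrate / %): 4.00: 11, 91; 8.00: 17, 82; 12.0: 26, 77; 15.0: 27, 72; 20.0: 35, 66
- north-east (time / h: target / %, substrate / %): 1.50: 9, 93; 3.00: 11, 90; 6.00: 16, 83; 12.0: 31, 70; 20.0: 41, 56
- west (time / h: target / %, substrate / %): 1.50: 1, 100; 3.00: 1, 98; 6.00: 4, 96; 12.0: 5, 95; 20.0: 12, 91

(standard deviation of a reading: 1.5 percentage points)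

1. the winner by amount of target, in percent of the substrate charged; "neither" if no more than 2 percentage points parts them (alpha / eta / neither)
2. how much target is there at the end, in percent of the substrate charged: alpha
3. how much target is there at the end, in percent of the substrate charged: eta

- the numbers in the tables scatter by 1.5 percentage points (one standard deviation)
- reactions considered so far: catalyst intermediate A -> catalyst intermediate B; free catalyst -> spent catalyst; partner + free catalyst <-> catalyst intermediate A; catalyst intermediate C + capture agent -> trapped intermediate; catalyst intermediate C -> free catalyst + target; substrate + catalyst intermediate B <-> catalyst intermediate C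

At 55 °C, over 20.0 h, the north-west run made 20.0 mM of target and the west run 22.8 mM. Substrate charged differs by a factor of 3.33, but these readings differ by only 1.14. So we follow the partner, which is the limiting reagent in both new flasks, with one partner used per target.

Taking the fraction of partner left after time t as exp(−kt), the north-west run gives 0.0272 /h. The north-east run, with 41.0 mM at 66 °C, gives 0.0994 /h. Interpolating ln k in temperature gives 0.0491 /h at 60 °C. This k is our partner clock, the first-order constant of partner use.

Over 30 h the clock uses 77.1% of the partner, which is 36.6 mM of target. Our reckoning is therefore 18.3% for alpha and 73.2% for eta. The forecast chose eta, with 17.5% (14% to 21%) for alpha and 68% (55% to 80%) for eta, holding that "The target made in absolute terms is what counts." Our figure for eta stands higher than the forecast's.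

The simulation gives 19.9% for alpha and 72.9% for eta, so eta has more.

    catalyst intermediate A → catalyst intermediate B (k = 0.430 /min, Ea = 93.0 kJ/mol)
    free catalyst → spent catalyst (k = 5.80 × 10⁻⁶ /min, Ea = 129 kJ/mol)
    partner + free catalyst ⇌ catalyst intermediate A (K = 1700 /M, k = 67.0 /M/min, Ea = 49.0 kJ/mol, ΔH = −62.0 kJ/mol)
    catalyst intermediate C + capture agent → trapped intermediate (k = 56.0 /M/min, Ea = 59.0 kJ/mol)
    catalyst intermediate C → free catalyst + target (k = 220 /min, Ea = 80.0 kJ/mol)
    substrate + catalyst intermediate B ⇌ catalyst intermediate C (K = 53.0 /M, k = 61.0 /M/min, Ea = 70.0 kJ/mol, ΔH = −54.0 kJ/mol)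
    (constants at 60 °C)

As concentrations, alpha holds 39.7 mM of target and eta 36.5 mM, a ratio of 1.09, while their substrate charges stand at 4.00. In eta, 23% of the partner is left at 30 h, where the clock gave 22.9%. We run the same clock on the neighbour flask, eta stopped at 12 h. It leaves 55.5% of the partner and gives 42.3% of target. That neighbour flask shows 59% of the partner left and 39.0% of target.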